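A living end survives each addition of free monomer, so I began with a flask that keeps a fixed number of ends. There, each free monomer has the same chance per minute of being taken. The loss is then pseudo-first-order, and the fraction f of the charge still free obeys ln(1/f) = k × ends × time.

| flask | free monomer | initiator | temperature | remark | time |
|---|---|---|---|---|---|
| birch | 0.025 M | 5 mM | 100 °C | run made earlier |  |
| theta | 0.050 M | 5.0 mM | 100 °C |  | 12 min |
| zeta | 0.050 M | 5.0 mM | 75 °C |  | 12 min |
birch run (percent of the free monomer charged)

| time / s | monomer in chains / % | free monomer / % |
|---|---|---|
| 10.0 | 3 | 95 |
| 15.0 | 5 | 94 |
| 25.0 | 10 | 91 |
| 40.0 | 16 | 79 |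
| 80.0 | 29 | 65 |

(each reading ± 2 percentage points)
- the flask with the highest amount of monomer in chains, in percent of the free monomer charged ("all alike" if they lie within 1.5 percentage points) (theta / zeta / all alike)
- final monomer in chains, as a percentage of the free monomer charged, in theta
- final monomer in chains, as a percentage of the free monomer charged, in zeta
- what is said of monomer in chains includes crystals
- crystals is a solid; its amount is given per volume of the solution
- what was read earlier has a scatter of 2 percentage points, one standard deviation
- steps that have been proposed: free monomer + initiator -> living end + monomer in chains; crystals <-> monomer in chains; 2 initiator -> spent initiator; monomer in chains <-> isomer of the product; free monomer + living end -> monomer in chains + living end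
- the earlier runs do not show what temperature does; that part of a forecast is a guess

I assumed that each initiator gives one end, and I read the last birch row. That gave the end constant, the logarithm of 1/f divided by initiator charge and time: 64.6 /M/min, a reading that carries the scatter. The monomer charge does not enter it, so for theta I reckoned a fraction left of 2.07%. The rest of the charge is shared between chains and whatever they become. The birch balance at its last reading falls 6 percentage points short, against a scatter of 2 points per reading, so I put no number on that share. For zeta, the birch run gives no end constant at its temperature.

The forecast named theta, with 72% in theta and 50% in zeta, and for zeta it said: “I guess Ea ≈ 60 kJ/mol, making it about 4 times slower”.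

The flasks gave all alike: 62.8% in theta and 62.8% in zeta. Theta held 1.37% free monomer, against my 2.07%, and 35.8% isomer. Zeta held 35.2% free monomer and 1.96% isomer.

    free monomer + initiator → living end + monomer in chains (k = 49.0 /M/min, Ea = 64.0 kJ/mol)
    crystals ⇌ monomer in chains, rate k2*(cs2 - [monomer in chains]) while solid is left; crystals form when [monomer in chains] > cs2 (solubility = 50.0 mM, k = 9.60 /min)
    2 initiator → spent initiator (k = 16.0 /M/min, Ea = 51.0 kJ/mol)
    monomer in chains ⇌ isomer of the product (K = 6.00, k = 0.0520 /min, Ea = 105 kJ/mol, ΔH = −66.0 kJ/mol)
    free monomer + living end → monomer in chains + living end, rate k5*[living end]*[free monomer] (k = 75.0 /M/min, Ea = 58.0 kJ/mol)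
    (constants at 100 °C)

So the equal chains hide different flasks. Zeta's free monomer gives its own end constant, 17.4 /M/min, lower than the birch reading. Take a neighbour of zeta with 0.0013 M initiator, read at the same time. Between zeta and this neighbour, at one temperature and read at one time, time drops out of my reckoning, and there the logarithms of 1/f stand as the initiator charges. That reckoning leaves 76.2% free. The neighbour held 75.4% free monomer and 23.9% monomer in chains.

The readings were computed for substances that don't exist.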